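**Retrosynthetic overview**

- Lactone numbering is O1, C2 (carbonyl), C3, C4, C5; ring A is the 4-hydroxy-3-methoxyphenyl ring on the C3 benzyl group, ring B the 3,4,5-trimethoxyphenyl ring on the C4 benzyl group. The lactone ring is closed last: hydrogenolysis of the benzylic C–O bond of a 2-aryl-tetrahydrofuran-3-carboxylic acid frees the C5 hydroxyl, which lactonises onto the C2 carboxyl.
- The strategy rests on one feature: C2 and C5 are the two CH2OH termini of the near-symmetric (2R,3R)-2,3-dibenzylbutane-1,4-diol 12, and only ring A has a free para-hydroxyl. Only the ring A benzylic carbon can therefore become a quinone methide. DDQ generates it and the C5 hydroxyl closes a temporary tetrahydrofuran (the first ring formed), leaving the C2 hydroxymethyl group free for oxidation.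
- Diol 12 comes from the (E)-1,4-diarylbut-2-ene 6 by enantioselective syn-diboration, one-carbon homologation of both C–B bonds, oxidation and phenol release; the two ends are never differentiated before the key step.
- Alkene 6 is assembled with defined E geometry from eugenol by cross-metathesis with vinylboronic acid pinacol ester, then benzyl Suzuki coupling with 3,4,5-trimethoxybenzyl bromide.
- Ring order: temporary tetrahydrofuran (step 7), then the γ-lactone (step 10), formed as the tetrahydrofuran is cleaved.

Key step: step 7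

Assumption: the facial sense of the Rh/Quinap diboration is taken from simple trans-alkenes, for which the (S)-ligand is understood to give the (R,R)-bis(boronate). (S)-Quinap is therefore specified for the (R,R) series, and the antipodal ligand would be used if the sense proved opposite.

**Route**

Step 1
Reactants: 1 eugenol (4-allyl-2-methoxyphenol)
Product: 2 (4-allyl-2-methoxyphenoxy)triisopropylsilane
Conditions: TIPSCl, imidazole, DMF, rt
Reagents that add atoms: triisopropylsilyl chloride, CC(C)[Si](Cl)(C(C)C)C(C)C
Why: Imidazole-promoted silyl ether formation masks the phenol for the borylation and organolithium steps, and the bulky aryl TIPS ether should withstand the mildly basic aqueous steps that follow.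

Step 2
Reactants: 2 (4-allyl-2-methoxyphenoxy)triisopropylsilane; 3 vinylboronic acid pinacol ester (4,4,5,5-tetramethyl-2-vinyl-1,3,2-dioxaborolane, 2 equiv)
Product: 4 (E)-2-[3-(3-methoxy-4-triisopropylsilyloxyphenyl)prop-1-en-1-yl]-4,4,5,5-tetramethyl-1,3,2-dioxaborolane
Conditions: second-generation Grubbs catalyst (H2IMes)(PCy3)Cl2Ru=CHPh (3 mol%), 1,4-benzoquinone (10 mol%), CH2Cl2, 40 °C
Reagents that add atoms: none
Why: Olefin cross-metathesis of a type 1 allylarene with the slowly homodimerising vinyl boronate should give the cross product selectively, the bulky boryl group favouring the E-alkenyl boronate, while benzoquinone suppresses Ru–H double-bond migration into conjugation.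

Step 3
Reactants: 4 the (E)-alkenyl boronate; 5 3,4,5-trimethoxybenzyl bromide (5-(bromomethyl)-1,2,3-trimethoxybenzene)
Product: 6 (E)-1-(3-methoxy-4-triisopropylsilyloxyphenyl)-4-(3,4,5-trimethoxyphenyl)but-2-ene
Conditions: Pd(PPh3)4 (5 mol%), K2CO3, THF/H2O (5:1), 65 °C
Reagents that add atoms: none
Why: Suzuki–Miyaura sp2–sp3 coupling of an alkenyl boronic ester with a benzylic bromide at zerovalent palladium proceeds with retention of alkene geometry, so the E configuration of 4 should be carried into 6.

Step 4
Reactants: 6 the (E)-1,4-diarylbut-2-ene; 7 bis(catecholato)diboron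
Product: 9 (2R,3R)-1-(3-methoxy-4-triisopropylsilyloxyphenyl)-4-(3,4,5-trimethoxyphenyl)butane-2,3-diyl bis(pinacol boronate), via bis(catechol boronate) 8 (not isolated)
Conditions: (nbd)Rh(acac) (5 mol%), (S)-Quinap (5 mol%), THF, rt; then pinacol, rt
Reagents that add atoms: pinacol, CC(C)(O)C(C)(C)O
Why: Rh/Quinap-catalysed enantioselective alkene diboration (B–B oxidative addition, alkene insertion, C–B reductive elimination) delivers both boryl groups to one face, so syn addition to the E-alkene fixes the like (R,R) relationship and the ligand fixes the absolute sense, and ester exchange with pinacol should give chromatography-stable boronates.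

Step 5
Reactants: 9 the (2R,3R)-bis(pinacol boronate)
Product: 11 (2R,3R)-2-(3-methoxy-4-triisopropylsilyloxybenzyl)-3-(3,4,5-trimethoxybenzyl)butane-1,4-diol, via homologated bis(boronate) 10 (not isolated)
Conditions: BrCH2Cl, n-BuLi, THF, −78 °C to rt; then NaBO3·4H2O, THF/H2O, rt
Reagents that add atoms: bromochloromethane, ClCBr; sodium perborate, [Na+].[O-]OB=O
Why: Matteson homologation (LiCH2Cl adds to each boron and the secondary alkyl group migrates 1,2 with loss of chloride and retention at carbon) inserts one CH2 into both C–B bonds, and perborate oxidation of the resulting primary boronates should give the 1,4-diol with both stereocentres intact and the silyl ether preserved.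

Step 6
Reactants: 11 the silyl-protected (2R,3R)-diol
Product: 12 (2R,3R)-2-(4-hydroxy-3-methoxybenzyl)-3-(3,4,5-trimethoxybenzyl)butane-1,4-diol
Conditions: TBAF, AcOH, THF, 0 °C
Reagents that add atoms: none
Why: Fluoride cleavage of the aryl silyl ether, buffered with acetic acid so that no free phenoxide is exposed, should release the ring A phenol without affecting the diol.

Step 7
Reactants: 12 the (2R,3R)-phenol diol
Product: 14 [(2S,3R,4R)-2-(4-hydroxy-3-methoxyphenyl)-4-(3,4,5-trimethoxybenzyl)tetrahydrofuran-3-yl]methanol (aryl trans to the hydroxymethyl group, hydroxymethyl cis to the benzyl group), via para-quinone methide 13 (not isolated)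
Conditions: DDQ (1.05 equiv), CH2Cl2/1,4-dioxane (4:1), 0 °C; aq NaHCO3 quench
Reagents that add atoms: none
Why: DDQ removes hydride from the ring A benzylic carbon through the phenol to give para-quinone methide 13, the known DDQ oxidation of 4-alkylphenols, and the closest model is the oxidative cyclisation of 4-hydroxybenzyl compounds that carry a pendant alcohol. The hydroxyl on C5 then adds to the exocyclic carbon in a 5-exo-trig oxa-conjugate addition that rearomatises ring A and closes the tetrahydrofuran, whereas the hydroxyl of the future C2 could only close an oxetane and so should stay free. The new benzylic stereocentre is expected trans to the neighbouring hydroxymethyl group, through an envelope transition state with the aryl group pseudo-equatorial and through reversible reopening to the quinone methide; its configuration is immaterial because step 10 erases it. The step needs oxidation at the ring A benzylic carbon only and O-capture rather than C-capture of the quinone methide. The first is secured because ring B has no free para-hydroxyl and cannot form a neutral quinone methide; the second should follow from the fast 5-exo closure at 0 °C with one equivalent of oxidant, which limits Friedel–Crafts capture by ring B and a second oxidation. Both stereocentres of the diol are untouched.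

Step 8
Reactants: 14 the tetrahydrofuran phenol alcohol
Product: 15 [(2S,3R,4R)-2-(4-benzyloxy-3-methoxyphenyl)-4-(3,4,5-trimethoxybenzyl)tetrahydrofuran-3-yl]methanol
Conditions: BnBr, K2CO3, DMF, rt
Reagents that add atoms: benzyl bromide, BrCc1ccccc1
Why: Williamson etherification under carbonate is chemoselective for the far more acidic phenol over the primary alcohol, and benzyl is chosen because it leaves in the same hydrogenolysis that later opens the ring.

Step 9
Reactants: 15 the O-benzyl tetrahydrofuran alcohol
Product: 16 (2S,3S,4R)-2-(4-benzyloxy-3-methoxyphenyl)-4-(3,4,5-trimethoxybenzyl)tetrahydrofuran-3-carboxylic acid (same spatial arrangement as 15; the C3 descriptor changes by priority only)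
Conditions: TEMPO (cat.), PhI(OAc)2, MeCN/H2O (1:1), rt
Reagents that add atoms: water, O
Why: Oxoammonium (TEMPO) catalysed oxidation with PhI(OAc)2 in aqueous acetonitrile takes the primary alcohol through the aldehyde hydrate to the carboxylic acid under near-neutral conditions that should spare the electron-rich arenes, the benzylic ether and the α-stereocentre.

Step 10
Reactants: 16 the tetrahydrofuran carboxylic acid
Product: 18 (3R,4R)-3-(4-hydroxy-3-methoxybenzyl)-4-(3,4,5-trimethoxybenzyl)dihydrofuran-2(3H)-one (target), via hydroxy acid 17 (not isolated)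
Conditions: H2 (1 atm), Pd/C, EtOAc/AcOH, rt; then TsOH·H2O (cat.), CH2Cl2, rt
Reagents that add atoms: none
Why: Palladium-catalysed hydrogenolysis should cleave both benzylic C–O bonds (the O-benzyl group and the aryl-activated C2–O bond of the 2-aryl-tetrahydrofuran), and the released γ-hydroxy acid closes to the γ-lactone by 5-exo-trig acyl substitution without touching C3 or C4, the trans-lactone also being the thermodynamic isomer should any C3 epimer arise.

**Compound list**

1 | eugenol (4-allyl-2-methoxyphenol) | C=CCc1ccc(O)c(OC)c1 | starting material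
2 | (4-allyl-2-methoxyphenoxy)triisopropylsilane | C=CCc1ccc(O[Si](C(C)C)(C(C)C)C(C)C)c(OC)c1 | intermediate
3 | vinylboronic acid pinacol ester | C=CB1OC(C)(C)C(C)(C)O1 | starting material
4 | (E)-2-[3-(3-methoxy-4-triisopropylsilyloxyphenyl)prop-1-en-1-yl]-4,4,5,5-tetramethyl-1,3,2-dioxaborolane | COc1cc(C/C=C/B2OC(C)(C)C(C)(C)O2)ccc1O[Si](C(C)C)(C(C)C)C(C)C | intermediate
5 | 3,4,5-trimethoxybenzyl bromide | COc1cc(CBr)cc(OC)c1OC | starting material
6 | (E)-1-(3-methoxy-4-triisopropylsilyloxyphenyl)-4-(3,4,5-trimethoxyphenyl)but-2-ene | COc1cc(C/C=C/Cc2cc(OC)c(OC)c(OC)c2)ccc1O[Si](C(C)C)(C(C)C)C(C)C | intermediate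
7 | bis(catecholato)diboron | B1(Oc2ccccc2O1)B1Oc2ccccc2O1 | starting material
8 | (2R,3R)-1-(3-methoxy-4-triisopropylsilyloxyphenyl)-4-(3,4,5-trimethoxyphenyl)butane-2,3-diyl bis(catechol boronate) | COc1cc(C[C@@H](B2Oc3ccccc3O2)[C@H](B2Oc3ccccc3O2)Cc2cc(OC)c(OC)c(OC)c2)ccc1O[Si](C(C)C)(C(C)C)C(C)C | intermediate (not isolated)
9 | (2R,3R)-1-(3-methoxy-4-triisopropylsilyloxyphenyl)-4-(3,4,5-trimethoxyphenyl)butane-2,3-diyl bis(pinacol boronate) | COc1cc(C[C@@H](B2OC(C)(C)C(C)(C)O2)[C@H](B2OC(C)(C)C(C)(C)O2)Cc2cc(OC)c(OC)c(OC)c2)ccc1O[Si](C(C)C)(C(C)C)C(C)C | intermediate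
10 | (2R,3R)-2-(3-methoxy-4-triisopropylsilyloxybenzyl)-3-(3,4,5-trimethoxybenzyl)butane-1,4-diyl bis(pinacol boronate) | COc1cc(C[C@@H](CB2OC(C)(C)C(C)(C)O2)[C@H](CB2OC(C)(C)C(C)(C)O2)Cc2cc(OC)c(OC)c(OC)c2)ccc1O[Si](C(C)C)(C(C)C)C(C)C | intermediate (not isolated)
11 | (2R,3R)-2-(3-methoxy-4-triisopropylsilyloxybenzyl)-3-(3,4,5-trimethoxybenzyl)butane-1,4-diol | COc1cc(C[C@@H](CO)[C@H](CO)Cc2cc(OC)c(OC)c(OC)c2)ccc1O[Si](C(C)C)(C(C)C)C(C)C | intermediate
12 | (2R,3R)-2-(4-hydroxy-3-methoxybenzyl)-3-(3,4,5-trimethoxybenzyl)butane-1,4-diol | COc1cc(C[C@@H](CO)[C@H](CO)Cc2cc(OC)c(OC)c(OC)c2)ccc1O | intermediate (key-step precursor)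
13 | para-quinone methide of 12 (2-methoxy-4-alkylidenecyclohexa-2,5-dienone) | COC1=CC(=C[C@@H](CO)[C@H](CO)Cc2cc(OC)c(OC)c(OC)c2)C=CC1=O | intermediate (not isolated)
14 | [(2S,3R,4R)-2-(4-hydroxy-3-methoxyphenyl)-4-(3,4,5-trimethoxybenzyl)tetrahydrofuran-3-yl]methanol | COc1cc([C@H]2OC[C@H](Cc3cc(OC)c(OC)c(OC)c3)[C@@H]2CO)ccc1O | intermediate (key-step product)
15 | [(2S,3R,4R)-2-(4-benzyloxy-3-methoxyphenyl)-4-(3,4,5-trimethoxybenzyl)tetrahydrofuran-3-yl]methanol | COc1cc([C@H]2OC[C@H](Cc3cc(OC)c(OC)c(OC)c3)[C@@H]2CO)ccc1OCc1ccccc1 | intermediate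
16 | (2S,3S,4R)-2-(4-benzyloxy-3-methoxyphenyl)-4-(3,4,5-trimethoxybenzyl)tetrahydrofuran-3-carboxylic acid | COc1cc([C@H]2OC[C@H](Cc3cc(OC)c(OC)c(OC)c3)[C@@H]2C(=O)O)ccc1OCc1ccccc1 | intermediate
17 | (2R,3R)-4-hydroxy-2-(4-hydroxy-3-methoxybenzyl)-3-(3,4,5-trimethoxybenzyl)butanoic acid | COc1cc(C[C@@H](C(=O)O)[C@H](CO)Cc2cc(OC)c(OC)c(OC)c2)ccc1O | intermediate (not isolated)
18 | (3R,4R)-3-(4-hydroxy-3-methoxybenzyl)-4-(3,4,5-trimethoxybenzyl)dihydrofuran-2(3H)-one | COc1cc(C[C@H]2C(=O)OC[C@@H]2Cc2cc(OC)c(OC)c(OC)c2)ccc1O | target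

**Step count and risks**

Total step count: 10. Longest linear sequence: 10 steps (eugenol 1 to target 18).

Steps most likely to fail:

1. Step 7 (key step). The quinone methide may be captured at carbon by the electron-rich ring B (Friedel–Crafts closure to an aryltetralin), or the product may be oxidised a second time at its new benzylic ether position. Fallback, setting out from 12 and returning at 14: oxidation and ring closure are separated. DDQ oxidation is run in methanol at 0 °C, so that the solvent captures the quinone methide at once and gives (2R,3R)-2-[(4-hydroxy-3-methoxyphenyl)(methoxy)methyl]-3-(3,4,5-trimethoxybenzyl)butane-1,4-diol F1 as a mixture of benzylic epimers. The ring is then closed by acid-catalysed etherification (PPTS cat., CH2Cl2, rt), the C5 hydroxyl displacing methanol through the phenol-stabilised benzylic cation in a 5-exo closure to give 14.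

2. Step 4. Facial selectivity on this bis-benzylic alkene may be poor, or β-hydride elimination and reinsertion at rhodium may move the double bond and give regioisomeric boronates. Fallback, setting out from 5 and returning at 11: stereocontrol is taken from a chiral butenolide instead of a catalyst.
   - Vanillin is silylated (TIPSCl, imidazole) to 3-methoxy-4-(triisopropylsilyloxy)benzaldehyde F2.
   - F2 is converted with propane-1,3-dithiol and BF3·OEt2 into 2-[3-methoxy-4-(triisopropylsilyloxy)phenyl]-1,3-dithiane F3.
   - Lithiated F3 (n-BuLi, THF, −78 °C) adds to commercial (5R)-5-(l-menthyloxy)furan-2(5H)-one, O=C1C=C[C@H](O[C@@H]2C[C@H](C)CC[C@H]2C(C)C)O1, anti to the menthyloxy group. The enolate is alkylated by 5 anti to the new substituent, which should give (3R,4R,5R)-4-{2-[3-methoxy-4-(triisopropylsilyloxy)phenyl]-1,3-dithian-2-yl}-5-(l-menthyloxy)-3-(3,4,5-trimethoxybenzyl)dihydrofuran-2(3H)-one F4.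
   - Raney Ni desulfurisation gives (3R,4R,5R)-4-(3-methoxy-4-triisopropylsilyloxybenzyl)-5-(l-menthyloxy)-3-(3,4,5-trimethoxybenzyl)dihydrofuran-2(3H)-one F5.
   - LiAlH4 in THF reduces both the lactone carbonyl and the acetal carbon to hydroxymethyl groups, releasing menthol and giving 11. The placement of the two rings in F5 is of no consequence, because the two ends become equivalent again in the diol.

3. Step 5. The second insertion may stall at the hindered vicinal boronate, or excess carbenoid may insert again into the primary boronate formed first. Fallback, setting out from 9 and returning at 11: each C–B bond is converted into a C–vinyl bond by Zweifel olefination (vinylmagnesium bromide, THF/DMSO; I2; NaOMe, MeOH), with retention at carbon. This gives triisopropyl{2-methoxy-4-[3-(3,4,5-trimethoxybenzyl)-2-vinylpent-4-en-1-yl]phenoxy}silane F6, with both stereocentres as in 9. Oxidative cleavage of both vinyl groups (OsO4 cat., NaIO4, 2,6-lutidine, dioxane/H2O) gives 2-(3-methoxy-4-triisopropylsilyloxybenzyl)-3-(3,4,5-trimethoxybenzyl)succinaldehyde F7, which is not isolated but reduced at once with NaBH4 to 11.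

**Further compounds**

F1 | step 7 | (2R,3R)-2-[(4-hydroxy-3-methoxyphenyl)(methoxy)methyl]-3-(3,4,5-trimethoxybenzyl)butane-1,4-diol (benzylic epimers) | COc1cc(C(OC)[C@@H](CO)[C@H](CO)Cc2cc(OC)c(OC)c(OC)c2)ccc1O
F2 | step 4 | 3-methoxy-4-(triisopropylsilyloxy)benzaldehyde | COc1cc(C=O)ccc1O[Si](C(C)C)(C(C)C)C(C)C
F3 | step 4 | 2-[3-methoxy-4-(triisopropylsilyloxy)phenyl]-1,3-dithiane | COc1cc(C2SCCCS2)ccc1O[Si](C(C)C)(C(C)C)C(C)C
F4 | step 4 | (3R,4R,5R)-4-{2-[3-methoxy-4-(triisopropylsilyloxy)phenyl]-1,3-dithian-2-yl}-5-(l-menthyloxy)-3-(3,4,5-trimethoxybenzyl)dihydrofuran-2(3H)-one | O=C1[C@H](Cc2cc(OC)c(OC)c(OC)c2)[C@@H](C2(SCCCS2)c2ccc(O[Si](C(C)C)(C(C)C)C(C)C)c(OC)c2)[C@H](O[C@@H]2C[C@H](C)CC[C@H]2C(C)C)O1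
F5 | step 4 | (3R,4R,5R)-4-(3-methoxy-4-triisopropylsilyloxybenzyl)-5-(l-menthyloxy)-3-(3,4,5-trimethoxybenzyl)dihydrofuran-2(3H)-one | O=C1[C@H](Cc2cc(OC)c(OC)c(OC)c2)[C@@H](Cc2ccc(O[Si](C(C)C)(C(C)C)C(C)C)c(OC)c2)[C@H](O[C@@H]2C[C@H](C)CC[C@H]2C(C)C)O1
F6 | step 5 | triisopropyl{2-methoxy-4-[3-(3,4,5-trimethoxybenzyl)-2-vinylpent-4-en-1-yl]phenoxy}silane (stereocentres as in 9) | COc1cc(C[C@@H](C=C)[C@H](C=C)Cc2cc(OC)c(OC)c(OC)c2)ccc1O[Si](C(C)C)(C(C)C)C(C)C
F7 | step 5 | 2-(3-methoxy-4-triisopropylsilyloxybenzyl)-3-(3,4,5-trimethoxybenzyl)succinaldehyde (stereocentres as in 9) | COc1cc(C[C@@H](C=O)[C@H](C=O)Cc2cc(OC)c(OC)c(OC)c2)ccc1O[Si](C(C)C)(C(C)C)C(C)C
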